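**Retrosynthetic overview**
- The acid comes from its methyl ester. The C5–alkenyl bond is made last, by Lewis-acid substitution of a 5-methoxy-1,2-dioxolane (cyclic peroxycarbenium ion) with the complete (E)-alkenyltrifluoroborate side chain.
- The side chain comes from copper-catalysed methylboration of an enyne, whose stereocentre is set by Johnson–Claisen chirality transfer from (R,E)-hept-4-en-3-ol.
- The acrylate arm comes from one-pot oxidation/Wittig of a C3 hydroxymethyl group.
- Only one ring is formed (the 1,2-dioxolane), in one operation: H2O2 opens an (R)-2,2-disubstituted epoxide at its tertiary carbon with inversion and closes onto the C5 ketone.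
- Key C–C bond (C4–C5): lithiated 2-ethyl-1,3-dithiane (a propanoyl anion equivalent) joins a Sharpless-derived 2-ethylglycidyl tosylate with epoxide relay.

Assumption: ring atoms are numbered O1, O2, C3 (acrylate carbon), C4, C5 (side-chain carbon); the ketal carbon of 11–14 is carried as both epimers because it is re-ionised in step 11.

**Step 1**
Reactants: 1 2-ethylacrolein (2-methylidenebutanal)
Product: 2 2-methylidenebutan-1-ol
Conditions: NaBH4, CeCl3·7H2O, MeOH, 0 °C
Reagents that add atoms: none
Why: Luche reduction delivers hydride 1,2 to the enal and leaves the 1,1-disubstituted alkene untouched; no stereocentre is formed.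

**Step 2**
Reactants: 2 2-methylidenebutan-1-ol
Product: 4 [(2R)-2-ethyloxiran-2-yl]methyl 4-methylbenzenesulfonate, via [(2S)-2-ethyloxiran-2-yl]methanol 3 (not isolated)
Conditions: Ti(OiPr)4 (5 mol %), L-(+)-diisopropyl tartrate (6 mol %), cumene hydroperoxide, 3 Å MS, CH2Cl2, −20 °C; then P(OMe)3; then TsCl, Et3N, DMAP (cat.), −10 to 0 °C
Reagents that add atoms: cumene hydroperoxide (CC(C)(OO)c1ccccc1); 4-toluenesulfonyl chloride (Cc1ccc(cc1)S(=O)(=O)Cl)
Why: Sharpless asymmetric epoxidation of a 2-substituted allylic alcohol with the L-(+)-tartrate catalyst gives the (S)-epoxy alcohol (same facial sense as (S)-glycidol and (S)-2-methylglycidol, ca. 90–94% ee expected), and in situ tosylation avoids isolating the small water-soluble epoxy alcohol (the descriptor becomes R only because the CIP ranks change).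

**Step 3**
Reactants: 5 1,3-dithiane; 4 [(2R)-2-ethyloxiran-2-yl]methyl 4-methylbenzenesulfonate
Product: 8 2-ethyl-2-{[(2R)-2-ethyloxiran-2-yl]methyl}-1,3-dithiane, via 2-ethyl-1,3-dithiane 6 (not isolated), via lithium tosyloxy alkoxide 7 (not isolated)
Conditions: 5, n-BuLi, THF, −30 °C; EtBr, −78 to 0 °C; n-BuLi, −25 °C, 3 h; then 4, DMPU, −78 to 0 °C
Reagents that add atoms: bromoethane (CCBr)
Why: Corey–Seebach acyl anion chemistry run as a one-flask linchpin sequence, in which lithiated 5 is ethylated, 6 is lithiated again and this propanoyl anion equivalent opens the terminal epoxide CH2 of 4 (as with epichlorohydrin), after which the tertiary alkoxide 7 displaces the tosylate (3-exo-tet) to give the transposed 2,2-disubstituted epoxide; no bond to the stereocentre is broken, so the (R) configuration of 8 follows directly from 4.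

**Step 4**
Reactants: 8 2-ethyl-2-{[(2R)-2-ethyloxiran-2-yl]methyl}-1,3-dithiane
Product: 9 1-[(2R)-2-ethyloxiran-2-yl]butan-2-one
Conditions: MeI, CaCO3, MeCN/H2O (9:1), 35 °C; used crude
Reagents that add atoms: water (O)
Why: S-methylation and hydrolysis of the dithiane, buffered by CaCO3, unmasks the ketone under near-neutral conditions that spare the acid- and base-sensitive β,γ-epoxy ketone; the stereocentre is untouched.

**Step 5**
Reactants: 9 1-[(2R)-2-ethyloxiran-2-yl]butan-2-one
Product: 12 [(3S)-3,5-diethyl-5-methoxy-1,2-dioxolan-3-yl]methanol (both C5 epimers), via hydroperoxy ketone 10 (not isolated), via dioxolan-3-ol 11 (not isolated)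
Conditions: H2O2 (ca. 2 M in Et2O), H3PMo12O40 (3 mol %), 0 °C to rt; aqueous wash; then MeOH, TsOH·H2O (5 mol %), rt
Reagents that add atoms: hydrogen peroxide (OO); methanol (CO)
Why: H3PMo12O40-catalysed perhydrolysis of the 2,2-disubstituted epoxide (by H2O2 itself or by the ketone perhydrate; both tertiary-selective, 5-exo paths converge) forms the tertiary C–OO bond with inversion and so sets the (S) peroxide carbon, the hydroperoxide then closes onto the ketone to the 1,2-dioxolan-3-ol, and acid-catalysed exchange in MeOH gives the methyl peroxyketal.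

**Step 6**
Reactants: 12 [(3S)-3,5-diethyl-5-methoxy-1,2-dioxolan-3-yl]methanol
Product: 14 methyl (2E)-3-[(3S)-3,5-diethyl-5-methoxy-1,2-dioxolan-3-yl]prop-2-enoate, via peroxy aldehyde 13 (not isolated)
Conditions: Dess–Martin periodinane, Ph3P=CHCO2Me, CH2Cl2, 0 °C to rt
Reagents that add atoms: methyl (triphenylphosphoranylidene)acetate (COC(=O)C=P(c1ccccc1)(c1ccccc1)c1ccccc1)
Why: Dess–Martin oxidation in the presence of the stabilised ylide (one-pot oxidation–Wittig) traps the non-enolisable α-peroxy aldehyde as the (E)-enoate (E > 20:1 expected) without touching the O–O bond or the stereocentre.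

**Step 7**
Reactants: 15 (2E)-pent-2-enal
Product: 16 (3R,4E)-hept-4-en-3-ol
Conditions: Et2Zn, (2R)-(+)-3-exo-(dimethylamino)isoborneol (5 mol %), toluene, 0 °C; aq. NH4Cl
Reagents that add atoms: diethylzinc (CC[Zn]CC)
Why: Noyori amino-alcohol-catalysed 1,2-addition of Et2Zn to the enal; the (2R)-ligand is the mirror image of the one that gives (S)-1-phenylpropanol and therefore gives the (R)-allylic alcohol (ca. 90% ee expected).

**Step 8**
Reactants: 16 (3R,4E)-hept-4-en-3-ol
Product: 17 ethyl (3R,4E)-3-ethylhept-4-enoate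
Conditions: MeC(OEt)3, EtCO2H (cat.), 140 °C, EtOH distilled off
Reagents that add atoms: triethyl orthoacetate (CC(OCC)(OCC)OCC)
Why: Johnson–Claisen rearrangement through a chair transition state with the carbinol ethyl group equatorial transfers the (R) carbinol chirality suprafacially to the new (3R) stereocentre and gives the (E)-alkene.

**Step 9**
Reactants: 17 ethyl (3R,4E)-3-ethylhept-4-enoate
Product: 19 (4R,5E)-4-ethyloct-5-en-1-yne, via (3R,4E)-3-ethylhept-4-enal 18 (not isolated)
Conditions: i-Bu2AlH, CH2Cl2, −78 °C; then MeOH, K2CO3, dimethyl (1-diazo-2-oxopropyl)phosphonate, −78 °C to rt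
Reagents that add atoms: dimethyl (1-diazo-2-oxopropyl)phosphonate (CC(=O)C(=[N+]=[N-])P(=O)(OC)OC)
Why: Low-temperature i-Bu2AlH reduction stops at the aluminium hemiacetal, which releases the aldehyde in the same flask for Ohira–Bestmann (Seyferth–Gilbert) homologation to the terminal alkyne; the stereocentre is β to the carbonyl and cannot epimerise.

**Step 10**
Reactants: 19 (4R,5E)-4-ethyloct-5-en-1-yne
Product: 21 potassium [(1E,4R,5E)-4-ethyl-2-methylocta-1,5-dien-1-yl]trifluoroborate, via alkenyl pinacol boronate 20 (not isolated)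
Conditions: CuCl (5 mol %), Xantphos (5 mol %), B2pin2, NaOtBu, MeI, THF, rt; then KHF2, MeOH/H2O, rt
Reagents that add atoms: bis(pinacolato)diboron (CC1(C)OB(OC1(C)C)B1OC(C)(C)C(C)(C)O1); iodomethane (CI); potassium hydrogen difluoride (F.[F-].[K+])
Why: Copper-catalysed syn-methylboration (formal carboboration) of the terminal alkyne puts boron on the terminal carbon and methyl on the internal carbon cis to each other, which fixes the (E)-trisubstituted alkene, and KHF2 converts the boronate to the crystalline trifluoroborate.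

**Step 11**
Reactants: 14 methyl (2E)-3-[(3S)-3,5-diethyl-5-methoxy-1,2-dioxolan-3-yl]prop-2-enoate; 21 potassium [(1E,4R,5E)-4-ethyl-2-methylocta-1,5-dien-1-yl]trifluoroborate
Product: 22 methyl (2E)-3-{(3S,5R)-3,5-diethyl-5-[(1E,4R,5E)-4-ethyl-2-methylocta-1,5-dien-1-yl]-1,2-dioxolan-3-yl}prop-2-enoate
Conditions: BF3·OEt2, CH2Cl2/MeCN (5:1), −40 to 0 °C; cold aq. NaHCO3; chromatography
Reagents that add atoms: none
Why: Proposed new method: BF3 ionises the methyl peroxyketal to a cyclic peroxycarbenium ion (as in the known Lewis-acid substitutions of 3-alkoxy-1,2-dioxolanes by allylsilanes and silyl enol ethers) and unmasks the alkenyl-BF2 species, whose electron-rich trisubstituted alkene attacks ipso with retention of geometry (closest known reaction: BF3-promoted coupling of potassium alkenyltrifluoroborates with acetal-derived oxocarbenium ions); inside attack on the envelope that keeps the C3 ethyl group pseudo-equatorial and the flat enoate arm pseudo-axial places the new alkenyl group cis to the enoate and sets (5R) (ca. 3:1 expected, minor C5 epimer removed by chromatography).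

**Step 12**
Reactants: 22 methyl (2E)-3-{(3S,5R)-3,5-diethyl-5-[(1E,4R,5E)-4-ethyl-2-methylocta-1,5-dien-1-yl]-1,2-dioxolan-3-yl}prop-2-enoate
Product: 23 (2E)-3-{(3S,5R)-3,5-diethyl-5-[(1E,4R,5E)-4-ethyl-2-methylocta-1,5-dien-1-yl]-1,2-dioxolan-3-yl}prop-2-enoic acid (CNP0249416.2)
Conditions: LiOH·H2O, THF/MeOH/H2O (3:1:1), 0 °C to rt; then 1 M HCl to pH 3
Reagents that add atoms: water (O)
Why: Saponification cleaves the methyl ester without harming the 1,2-dioxolane, which has no hydrogen on either peroxide carbon and so cannot undergo base-induced Kornblum–DeLaMare fragmentation; no stereocentre is affected.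

**Compound list**
1 | 2-ethylacrolein (2-methylidenebutanal) | CCC(=C)C=O | starting material
2 | 2-methylidenebutan-1-ol | CCC(=C)CO | intermediate
3 | [(2S)-2-ethyloxiran-2-yl]methanol | OC[C@@]1(CC)CO1 | intermediate
4 | [(2R)-2-ethyloxiran-2-yl]methyl 4-methylbenzenesulfonate | Cc1ccc(cc1)S(=O)(=O)OC[C@@]1(CC)CO1 | intermediate
5 | 1,3-dithiane | C1CSCSC1 | starting material
6 | 2-ethyl-1,3-dithiane | CCC1SCCCS1 | intermediate
7 | lithium (2R)-2-[(2-ethyl-1,3-dithian-2-yl)methyl]-1-[(4-methylbenzenesulfonyl)oxy]butan-2-olate | [Li+].CCC1(SCCCS1)C[C@@](CC)([O-])COS(=O)(=O)c1ccc(C)cc1 | intermediate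
8 | 2-ethyl-2-{[(2R)-2-ethyloxiran-2-yl]methyl}-1,3-dithiane | CCC1(SCCCS1)C[C@@]1(CC)OC1 | intermediate
9 | 1-[(2R)-2-ethyloxiran-2-yl]butan-2-one | CCC(=O)C[C@@]1(CC)OC1 | intermediate
10 | (5S)-5-hydroperoxy-5-(hydroxymethyl)heptan-3-one | CCC(=O)C[C@](CO)(CC)OO | intermediate
11 | (5S)-3,5-diethyl-5-(hydroxymethyl)-1,2-dioxolan-3-ol (both C3 epimers) | CCC1(O)C[C@](CO)(CC)OO1 | intermediate
12 | [(3S)-3,5-diethyl-5-methoxy-1,2-dioxolan-3-yl]methanol (both C5 epimers) | CCC1(OC)C[C@](CO)(CC)OO1 | intermediate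
13 | (3S)-3,5-diethyl-5-methoxy-1,2-dioxolane-3-carbaldehyde (both C5 epimers) | CCC1(OC)C[C@](C=O)(CC)OO1 | intermediate
14 | methyl (2E)-3-[(3S)-3,5-diethyl-5-methoxy-1,2-dioxolan-3-yl]prop-2-enoate (both C5 epimers) | CCC1(OC)C[C@](/C=C/C(=O)OC)(CC)OO1 | intermediate
15 | (2E)-pent-2-enal | CC/C=C/C=O | starting material
16 | (3R,4E)-hept-4-en-3-ol | CC/C=C/[C@H](O)CC | intermediate
17 | ethyl (3R,4E)-3-ethylhept-4-enoate | CC/C=C/[C@H](CC)CC(=O)OCC | intermediate
18 | (3R,4E)-3-ethylhept-4-enal | CC/C=C/[C@H](CC)CC=O | intermediate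
19 | (4R,5E)-4-ethyloct-5-en-1-yne | CC/C=C/[C@H](CC)CC#C | intermediate
20 | 2-[(1E,4R,5E)-4-ethyl-2-methylocta-1,5-dien-1-yl]-4,4,5,5-tetramethyl-1,3,2-dioxaborolane | CC/C=C/[C@H](CC)C/C(C)=C/B1OC(C)(C)C(C)(C)O1 | intermediate
21 | potassium [(1E,4R,5E)-4-ethyl-2-methylocta-1,5-dien-1-yl]trifluoroborate | [K+].CC/C=C/[C@H](CC)C/C(C)=C/[B-](F)(F)F | intermediate
22 | methyl (2E)-3-{(3S,5R)-3,5-diethyl-5-[(1E,4R,5E)-4-ethyl-2-methylocta-1,5-dien-1-yl]-1,2-dioxolan-3-yl}prop-2-enoate | CC/C=C/[C@H](CC)C/C(C)=C/[C@@]1(CC)C[C@](/C=C/C(=O)OC)(CC)OO1 | intermediate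
23 | (2E)-3-{(3S,5R)-3,5-diethyl-5-[(1E,4R,5E)-4-ethyl-2-methylocta-1,5-dien-1-yl]-1,2-dioxolan-3-yl}prop-2-enoic acid | CC/C=C/[C@H](CC)C/C(C)=C/[C@@]1(CC)C[C@](/C=C/C(=O)O)(CC)OO1 | target

**Step count**
Total: 12 steps. Longest linear sequence: 8 steps (1, 2, 3, 4, 5, 6, 11, 12) from 2-ethylacrolein; the side chain takes 4 steps (7–10).

**Steps most likely to fail, each with a fallback**

Step 3. The two electrophilic sites of 4 lead to opposite enantiomers of 8, so any direct displacement of the tosylate that competes with epoxide opening erodes the ee; the second lithiation in the same flask may also be incomplete. The fallback sets out from 3, which is silylated in the epoxidation flask (TBSCl, imidazole) to tert-butyl{[(2R)-2-ethyloxiran-2-yl]methoxy}dimethylsilane F1. Separately prepared, lithiated 6 can then only open the epoxide CH2, giving (2R)-1-{[tert-butyl(dimethyl)silyl]oxy}-2-[(2-ethyl-1,3-dithian-2-yl)methyl]butan-2-ol F2. Bu4NF frees (2R)-2-[(2-ethyl-1,3-dithian-2-yl)methyl]butane-1,2-diol F3, and tosylation of the primary hydroxyl gives (2R)-2-[(2-ethyl-1,3-dithian-2-yl)methyl]-2-hydroxybutyl 4-methylbenzenesulfonate F4. K2CO3 in MeOH closes the epoxide and the sequence comes back to the route at 8 with the same configuration.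

Step 5. The β,γ-epoxy ketone 9 can isomerise to the γ-hydroxy enone or undergo Meinwald rearrangement before the peroxide ring closes, and partial ionisation at the tertiary carbon would lower the ee. The fallback sets out from 8: MeI and CaCO3 in MeOH/HC(OMe)3 convert the dithiane directly into the dimethyl ketal (2R)-2-(2,2-dimethoxybutyl)-2-ethyloxirane F5, which has no enolisable ketone next to the epoxide. H3PMo12O40 and ethereal H2O2 then open the epoxide intermolecularly at the tertiary carbon with inversion to (2S)-2-ethyl-2-hydroperoxy-4,4-dimethoxyhexan-1-ol F6. The same acid closes F6 by transketalisation and the sequence comes back to the route at 12.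

Step 11 (the most exposed step). Alkenyl transfer to a peroxycarbenium ion is unprecedented, the facial preference is expected to be modest, and the tertiary allylic C5–O bond of 22 can re-ionise if BF3 is not quenched cold. The fallback sets out from 12: acid (camphorsulfonic acid, 4 Å MS, CH2Cl2) closes the hydroxymethyl group onto the ketal carbon to give the bicyclic peroxyketal (1S,4R)-1,4-diethyl-2,3,5-trioxabicyclo[2.2.1]heptane F7. Alkyne 19 is carboaluminated (Me3Al, Cp2ZrCl2) to [(1E,4R,5E)-4-ethyl-2-methylocta-1,5-dien-1-yl]dimethylalumane F8. F8 binds the bridging ether oxygen of F7 and delivers the alkenyl group from the face that this oxygen leaves (retentive organoaluminium ketal cleavage), giving {(3S,5R)-3,5-diethyl-5-[(1E,4R,5E)-4-ethyl-2-methylocta-1,5-dien-1-yl]-1,2-dioxolan-3-yl}methanol F9 with the cis relationship enforced by the tether. One-pot Dess–Martin oxidation and Wittig reaction, through (3S,5R)-3,5-diethyl-5-[(1E,4R,5E)-4-ethyl-2-methylocta-1,5-dien-1-yl]-1,2-dioxolane-3-carbaldehyde F10, comes back to the route at 22.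

**Further compounds**
F1 | step 3 | tert-butyl{[(2R)-2-ethyloxiran-2-yl]methoxy}dimethylsilane | CC(C)(C)[Si](C)(C)OC[C@@]1(CC)CO1
F2 | step 3 | (2R)-1-{[tert-butyl(dimethyl)silyl]oxy}-2-[(2-ethyl-1,3-dithian-2-yl)methyl]butan-2-ol | CCC1(SCCCS1)C[C@@](CC)(O)CO[Si](C)(C)C(C)(C)C
F3 | step 3 | (2R)-2-[(2-ethyl-1,3-dithian-2-yl)methyl]butane-1,2-diol | CCC1(SCCCS1)C[C@@](CC)(O)CO
F4 | step 3 | (2R)-2-[(2-ethyl-1,3-dithian-2-yl)methyl]-2-hydroxybutyl 4-methylbenzenesulfonate | CCC1(SCCCS1)C[C@@](CC)(O)COS(=O)(=O)c1ccc(C)cc1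
F5 | step 5 | (2R)-2-(2,2-dimethoxybutyl)-2-ethyloxirane | CCC(OC)(OC)C[C@@]1(CC)OC1
F6 | step 5 | (2S)-2-ethyl-2-hydroperoxy-4,4-dimethoxyhexan-1-ol | CCC(OC)(OC)C[C@](CO)(CC)OO
F7 | step 11 | (1S,4R)-1,4-diethyl-2,3,5-trioxabicyclo[2.2.1]heptane | CC[C@@]12C[C@@](CC)(CO1)OO2
F8 | step 11 | [(1E,4R,5E)-4-ethyl-2-methylocta-1,5-dien-1-yl]dimethylalumane | CC/C=C/[C@H](CC)C/C(C)=C/[Al](C)C
F9 | step 11 | {(3S,5R)-3,5-diethyl-5-[(1E,4R,5E)-4-ethyl-2-methylocta-1,5-dien-1-yl]-1,2-dioxolan-3-yl}methanol | CC/C=C/[C@H](CC)C/C(C)=C/[C@@]1(CC)C[C@](CO)(CC)OO1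
F10 | step 11 | (3S,5R)-3,5-diethyl-5-[(1E,4R,5E)-4-ethyl-2-methylocta-1,5-dien-1-yl]-1,2-dioxolane-3-carbaldehyde | CC/C=C/[C@H](CC)C/C(C)=C/[C@@]1(CC)C[C@](C=O)(CC)OO1
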